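## Retrosynthetic overview

1. No ring is built: the fully oxygenated quinone ring is bought intact as 2,5-dihydroxy-1,4-benzoquinone (1), and the two outer benzene rings are bought ready-made as phenol.
2. Key disconnection: both quinone–aryl C–C bonds at once. The nucleophilic enol carbons of 1 are made electrophilic as phenyliodonium ylides (mono-ylide 2, bis-ylide 3) and each is joined to the nucleophilic para-carbon of one molecule of unprotected phenol (4), through mono-aryl ylide 5, to give atromentin (6).
3. Last disconnection: the acetate C–O bond. Only the two acidic quinone OH groups of 6 are ionised (salt 7), and one of them is acylated to give the target 8.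
4. Forward order: ylide formation → double C–H arylation → monoacetylation; three steps, no protecting groups.

Assumption 1: the target has no stereocentre (achiral quinone), so "single enantiomer" is taken to mean the constitution drawn and no stereocontrol is needed.
Assumption 2: BF3·OEt2 in step 2 is a Lewis-acid promoter that the balanced equation does not consume.
Assumption 3: step 2 builds two molecules of phenol (4) into the product, one per ylide centre (3 + 2 PhOH → 6 + 2 PhI); the second molecule is entered under "Reagents that add atoms".

## Route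

**Step 1**
Reactants: 1 2,5-dihydroxy-1,4-benzoquinone
Product: 3 2,5-dioxido-3,6-bis(phenyliodonio)-1,4-benzoquinone (bis-ylide), via mono(phenyliodonium) ylide 2 (not isolated)
Conditions: PhI(OAc)2 (2.1 equiv), CH2Cl2/MeCN 1:1, rt, 3 h, dark; filter the precipitate, wash with CH2Cl2/Et2O, use promptly
Reagents that add atoms: (diacetoxyiodo)benzene, CC(=O)OI(OC(C)=O)c1ccccc1
Why: Iodonium ylide (zwitterion) formation: the acidic enol exchanges acetate on iodine(III) and the nucleophilic enol carbon is iodinated with loss of AcOH, the reaction type established for 2-hydroxyquinones; one PhI(OAc)2 is used per enol carbon (1 → 2 → 3, four AcOH released in all), the insoluble bis-zwitterion precipitates and drives the second iodination, and no stereocentre is formed.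

**Step 2**
Reactants: 3 2,5-dioxido-3,6-bis(phenyliodonio)-1,4-benzoquinone; 4 phenol
Product: 6 2,5-dihydroxy-3,6-bis(4-hydroxyphenyl)-1,4-benzoquinone (atromentin), via mono-arylated mono-ylide 5 (not isolated)
Conditions: PhOH (10 equiv), BF3·OEt2 (3 equiv), CH2Cl2, −20 °C → rt, 12 h; 1 M HCl work-up; triturate off excess phenol, crystallise from AcOH
Reagents that add atoms: phenol (second molecule of 4), Oc1ccccc1
Why: Proposed new method: BF3 binds the oxido oxygen of each zwitterionic unit and turns it into an alkenyl(phenyl)iodonium, i.e. an enolonium equivalent, whose iodine-bearing ring carbon is attacked by the para-carbon of phenol (para favoured because the electrophilic carbon is flanked by two ring substituents), after which PhI leaves as a hypernucleofuge and the arene rearomatises; the first phenol gives 5 and a second phenol repeats the sequence at the remaining ylide centre to give 6 with two PhI released; the closest known reaction type is the BF3-mediated metal-free arylation of the phenyliodonium ylide of 2-hydroxy-1,4-naphthoquinone with activated arenes, extended here to a double coupling on a bis-ylide with free phenol as the π-nucleophile, and no stereocentre is formed.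

**Step 3**
Reactants: 6 atromentin
Product: 8 4-hydroxy-2,5-bis(4-hydroxyphenyl)-3,6-dioxocyclohexa-1,4-dien-1-yl acetate (atromentin mono-O-acetate; target), via atromentin bis(triethylammonium) salt 7 (not isolated)
Conditions: Et3N (2.0 equiv), THF, −40 °C; AcCl (1.0 equiv), −40 → 0 °C, 1 h; cold 0.5 M HCl; chromatography on acid-washed SiO2 (CH2Cl2/EtOAc, 0.5 % AcOH; no alcohols or amines); recover 6 and diacetate
Reagents that add atoms: acetyl chloride, CC(=O)Cl
Why: Selective O-acylation (vinylogous mixed-anhydride formation): exactly two equivalents of base ionise only the two quinone OH groups (vinylogous carboxylic acids, pKa about 3–6) while the phenols (pKa about 10) stay neutral and unreactive toward AcCl in the absence of free amine, the dianion is a better nucleophile than the product mono-anion so one equivalent of AcCl stops mainly at the monoacetate, and since all four quinone oxygens of the dianion are equivalent only one constitution can result.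

## Compound list

1 | 2,5-dihydroxy-1,4-benzoquinone | O=C1C=C(O)C(=O)C=C1O | starting material
2 | 2-hydroxy-5-oxido-6-(phenyliodonio)-1,4-benzoquinone (mono-ylide) | [O-]C1=C([I+]c2ccccc2)C(=O)C(O)=CC1=O | intermediate
3 | 2,5-dioxido-3,6-bis(phenyliodonio)-1,4-benzoquinone (bis-ylide) | [O-]C1=C([I+]c2ccccc2)C(=O)C([O-])=C([I+]c2ccccc2)C1=O | intermediate
4 | phenol | Oc1ccccc1 | starting material
5 | 2-hydroxy-3-(4-hydroxyphenyl)-5-oxido-6-(phenyliodonio)-1,4-benzoquinone | [O-]C1=C([I+]c2ccccc2)C(=O)C(O)=C(c2ccc(O)cc2)C1=O | intermediate
6 | 2,5-dihydroxy-3,6-bis(4-hydroxyphenyl)-1,4-benzoquinone (atromentin) | O=C1C(O)=C(c2ccc(O)cc2)C(=O)C(O)=C1c1ccc(O)cc1 | intermediate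
7 | atromentin bis(triethylammonium) salt (quinone OH groups ionised) | CC[NH+](CC)CC.CC[NH+](CC)CC.[O-]C1=C(c2ccc(O)cc2)C(=O)C([O-])=C(c2ccc(O)cc2)C1=O | intermediate
8 | 4-hydroxy-2,5-bis(4-hydroxyphenyl)-3,6-dioxocyclohexa-1,4-dien-1-yl acetate | CC(=O)OC1=C(c2ccc(O)cc2)C(=O)C(O)=C(c2ccc(O)cc2)C1=O | target

## Step count and risks

Total steps: 3. Longest linear sequence: 3.

**Step 2 (highest risk).** Possible failures are ortho/para mixtures, O-arylation of phenol, ring contraction of the ylide, or a stop at mono-aryl ylide 5. The fallback sets out from 3 and returns at 6. Instead of C–H attack by phenol, the two iodonium centres are used as pseudo-halides in a Pd-catalysed cross-coupling with two equivalents of (4-hydroxyphenyl)boronic acid (Pd(OAc)2 10 mol %, Na2CO3, DME/H2O, rt, then acidify). This is the known coupling type for hydroxyquinone iodonium ylides, and ipso-substitution at boron fixes the para regiochemistry. It gives atromentin 6 directly and makes no new compound (F0).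

**Step 3.** Possible failures are a statistical mono/di mixture, acyl transfer to the phenols, or hydrolysis of the labile acetoxyquinone. The fallback sets out from 6 and returns at 8. Exhaustive silylation of 6 (TBSCl 5 equiv, imidazole, DMF) gives 2,5-bis(tert-butyldimethylsilyloxy)-3,6-bis[4-(tert-butyldimethylsilyloxy)phenyl]-1,4-benzoquinone F1. Work-up with AcOH/THF/H2O cleaves the two quinone O-silyl groups, which are vinylogous silyl esters, and leaves 2,5-bis[4-(tert-butyldimethylsilyloxy)phenyl]-3,6-dihydroxy-1,4-benzoquinone F2. Monoacetylation as in step 3 (Et3N 2 equiv, AcCl 1 equiv) then gives 4-hydroxy-2,5-bis[4-(tert-butyldimethylsilyloxy)phenyl]-3,6-dioxocyclohexa-1,4-dien-1-yl acetate F3, now with no competing phenol. Desilylation under acidic, amine-free conditions (aq. HF, MeCN, 0 °C) gives 8.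

**Step 1.** Possible failures are incomplete bis-ylide formation, an intractable solid, or thermal decomposition. The fallback sets out from 1 and returns at 6. The polarity reversal is moved from the quinone to the arene: the enol carbons of 1 stay nucleophilic and are arylated twice with the aryl-cation equivalent 4-methoxybenzenediazonium tetrafluoroborate (2 equiv, NaOAc, acetone/H2O, 0 °C → rt, Meerwein-type arylation). This gives 2,5-dihydroxy-3,6-bis(4-methoxyphenyl)-1,4-benzoquinone F4. Demethylation with BBr3 (CH2Cl2, −78 °C → rt) then gives 6.

## Further compounds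

F0 | step 2 | none | none
F1 | step 3 | 2,5-bis(tert-butyldimethylsilyloxy)-3,6-bis[4-(tert-butyldimethylsilyloxy)phenyl]-1,4-benzoquinone | CC(C)(C)[Si](C)(C)OC1=C(c2ccc(O[Si](C)(C)C(C)(C)C)cc2)C(=O)C(O[Si](C)(C)C(C)(C)C)=C(c2ccc(O[Si](C)(C)C(C)(C)C)cc2)C1=O
F2 | step 3 | 2,5-bis[4-(tert-butyldimethylsilyloxy)phenyl]-3,6-dihydroxy-1,4-benzoquinone | O=C1C(O)=C(c2ccc(O[Si](C)(C)C(C)(C)C)cc2)C(=O)C(O)=C1c1ccc(O[Si](C)(C)C(C)(C)C)cc1
F3 | step 3 | 4-hydroxy-2,5-bis[4-(tert-butyldimethylsilyloxy)phenyl]-3,6-dioxocyclohexa-1,4-dien-1-yl acetate | CC(=O)OC1=C(c2ccc(O[Si](C)(C)C(C)(C)C)cc2)C(=O)C(O)=C(c2ccc(O[Si](C)(C)C(C)(C)C)cc2)C1=O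
F4 | step 1 | 2,5-dihydroxy-3,6-bis(4-methoxyphenyl)-1,4-benzoquinone | COc1ccc(cc1)C1=C(O)C(=O)C(c2ccc(OC)cc2)=C(O)C1=O
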